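## Analysis of the target

Sophoraisoflavone A (25) is a 3-arylchromen-4-one. Ring A carries hydroxyls at C5 and C7, ring C is the pyranone, and ring B (C1'–C6') is fused across C2'–C3' to a 2,2-dimethyl-2H-pyran whose oxygen sits on C2' and whose vinylic carbon sits on C3'; C4' keeps a free hydroxyl. There is no stereocentre, so the problem is one of constitution only. The sensitive groups are the electron-rich chromene double bond (acid, electrophiles, hydrogenation), ring C (opened at C2 by hydroxide or alkoxide) and three phenols. The difficulty is the direction of pyran annulation. Ring B is a resorcinol with C3' between two oxygens, and a C5 unit on C3' normally closes onto the less hindered O4' or gives mixtures. The target needs the oxygen on C2', next to the bond to C3.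

The strategy rests on C2' being ortho to C1', and on C1' carrying the carbon that becomes C3. That carbon can be held as a formyl group. A formyl group at C1' activates both C2' (ortho) and C4' (para) towards nucleophilic aromatic substitution, so activation alone does not distinguish them. If C2' bears fluorine and C4' already bears its oxygen as an ether, only C2' has both activation and a good leaving group. A tertiary alkoxide tethered to C3' through a cis alkene then has to form the C2'–O bond.

## Retrosynthetic reasoning

**Ring C and protecting groups (25 from 23).** The O1–C2 bond and the four acetal protecting groups are cut together. This leads back to enaminone 23, in which C2 is a β-amino enone carbon and both ortho oxygens of ring A are masked. Ring A is symmetric, so either ortho oxygen may close and no regiochemical question arises. The forward step needs acid only: it frees the phenols and lets one of them add to C2 and expel the amine.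

**C3–C4 (23 from 16 and 21).** Cutting this bond separates ring A as the acyl donor 21 (used as its chloride 22) from the enamine 16. The cut is made here because the nucleophilic carbon of 16 is the former formyl carbon of 10, so the carbon that activated the substitution becomes C3 without any change of oxidation level. The forward reaction is a C-acylation of an enamine.

**C2=C3 (16 from 10 and 13).** The enamine double bond is cut to aldehyde 10 and the α-amino phosphine oxide 13. This delivers the enamine directly and avoids a free arylacetaldehyde, which would be unstable and would need an acidic enol ether hydrolysis next to the chromene. Reagent 13 comes from 11 and 12 by a three-component condensation with a one-carbon aldehyde.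

**C2'–O, the key disconnection (10 from 9).** The aryl ether bond of the pyran is cut. The precursor 9 has fluorine on C2 of the benzaldehyde (C2' of the target) and a (Z)-3-hydroxy-3-methylbutenyl chain on C3. The forward step must add the tertiary alkoxide to the fluorine-bearing carbon and expel the halide. The gain is complete control of the annulation direction.

**Side chain (9 from 8, and 8 from 6 and 7).** The cis alkene is taken back to the alkyne 8, which allows a stereodefined semi-hydrogenation. The aryl–alkyne bond is cut to aryl iodide 6 and the commercial alkynol 7.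

**C3–I and O-protection (6 from 2, and 2 from 1).** The iodine is placed on the carbon flanked by fluorine and the protected oxygen, the most acidic ring position, by directed metalation while the formyl group is masked in the flask. The acetal protecting group on O4 is both the director and the mask of the C4' hydroxyl. It is introduced on commercial 1.

**Ring A acid (21 from 18, and 18 from 17).** The carboxyl carbon is cut from the ring. It is introduced by metalation between two acetal-protected oxygens and carboxylation. Starting from phloroglucinol (17) avoids a decarboxylation-prone trihydroxybenzoic acid.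

## Alternatives that were turned down

**Alternative 1: ring B by vinylketene–siloxyalkyne benzannulation.**
- Disconnection: C1'–C2', C2'–C3' and C4'–C5', so that ring B is built last on a finished chromone.
- Forward key step: the diazo ketone A2 undergoes Wolff rearrangement to a vinylketene. This adds the siloxyalkyne A3 in a [2+2] fashion; four-electron opening of the cyclobutenone and six-electron closure give the phenol A1.
- For: A1 has a free 2'-hydroxyl, a prenyl group on C3' and a silylated 4'-oxygen. The two ring-B oxygens are therefore differentiated by construction, which matches the chosen route in regiocontrol. Three ring bonds form in one step, which the chosen route cannot match.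
- Against: A1 is still a prenyl phenol, so the pyran needs a further oxidative cyclisation. A2 is a diazo dienone attached to a chromone whose C2=C3 bond can act as a dipolarophile or Michael acceptor. A photochemical Wolff step must compete with the chromone chromophore. A3 is sensitive and takes several steps to make.
- Comparison: the route would be longer and would rest on two fragile partners. The chosen route uses ionic steps on stable, commercial building blocks and delivers the chromene directly.

**Alternative 2: Friedel–Crafts closure of an aryloxyacrylic acid.**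
- Disconnection: C4–C4a of ring C.
- Forward key step: the (Z)-acid A5 is converted to its chloride under neutral conditions and acylates the phloroglucinol ring ortho to the enol ether oxygen, giving the tris-silyl ether A4.
- For: ring A is symmetric, so the acylation site is unambiguous. The final deprotection would use fluoride, not acid. On that point this alternative is stronger than the chosen route, which ends with an acidic step next to the chromene.
- Against: an acylium-type electrophile is generated next to the electron-rich chromene double bond. The acylation site is flanked by a bulky silyloxy group on a ring made less nucleophilic by silylation. The acid must have the Z geometry. A5 already contains the pyran-fused ring B, so the annulation problem is left unsolved.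
- Comparison: the chosen route solves the annulation problem first. It then closes ring C by phenol addition to an enaminone, which needs no electrophile near the chromene.

**Alternative 3: rhodium-catalysed salicylaldehyde–alkyne annulation.**
- Disconnection: C3–C4 and O1–C2.
- Forward key step: under rhodium catalysis with a copper oxidant, the formyl C–H bond of salicylaldehyde A7 adds across the aryl(silyl)alkyne A8 and the phenol oxygen closes, giving the 2-silyl chromone A6.
- For: ring C is assembled from two pieces in one step, a convergence the chosen route does not reach. A8 could be made from aldehyde 10 by one-carbon homologation, so this alternative is compatible with the chosen pyran closure.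
- Against: the sense of insertion of an alkyne bearing both aryl and silyl groups is not secure, and the wrong sense gives a flavone-type product. A7 is hindered by its 6-substituent. The chromene alkene can compete for the metal. A protodesilylation step is added, and the acidic deprotection at the end is the same as in the chosen route.
- Comparison: step counts are similar. The chosen route offers a ring C assembly whose regiochemistry is fixed by polarity.

Key step: step 5

## Remarks on the chemistry

- Intermediates 3, 4, 5 and 15 contain stereocentres that form without control and are destroyed in the same flask; their SMILES carry no descriptors.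
- The push–pull double bonds of enaminones 23 and 24 isomerise freely and are lost in step 11; they are written without a geometric descriptor.
- Benzaldehyde positions C1–C4 of compounds 2–9 correspond to C1'–C4' of the target.

## Route

**Step 1**
Reactants: 1 2-fluoro-4-hydroxybenzaldehyde
Product: 2 2-fluoro-4-(methoxymethoxy)benzaldehyde
Conditions: MOMCl, i-Pr2NEt, CH2Cl2, 0 °C to rt
Reagents that add atoms: chloromethyl methyl ether, COCCl
Why: O-alkylation of an acidic para-formyl phenol under amine base (Williamson-type); the MOM ether later directs metalation and survives every basic step.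

**Step 2**
Reactants: 2 2-fluoro-4-(methoxymethoxy)benzaldehyde
Product: 6 2-fluoro-3-iodo-4-(methoxymethoxy)benzaldehyde, via lithium amino alkoxide 3 (not isolated), via aryllithium 4 (not isolated), via iodinated amino alkoxide 5 (not isolated)
Conditions: 1-methylpiperazine, n-BuLi, THF, −78 °C; add 2; n-BuLi, −78 °C; I2, −78 °C; aq. Na2S2O3, H2O
Reagents that add atoms: iodine, II
Why: Directed ortho-metalation with in situ aldehyde protection: the lithium amide adds to the formyl group to give a tetrahedral amino alkoxide that is a weak director, so n-BuLi removes the proton at C3, acidified from both sides by fluorine and the MOM oxygen; iodine traps the aryllithium at −78 °C before LiF can be lost to an aryne, and aqueous work-up returns the aldehyde.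

**Step 3**
Reactants: 6 2-fluoro-3-iodo-4-(methoxymethoxy)benzaldehyde; 7 2-methylbut-3-yn-2-ol
Product: 8 2-fluoro-3-(3-hydroxy-3-methylbut-1-yn-1-yl)-4-(methoxymethoxy)benzaldehyde
Conditions: Pd(PPh3)2Cl2 (cat.), CuI (cat.), Et3N, THF, 45 °C
Reagents that add atoms: none
Why: Sonogashira coupling of an aryl iodide on a formyl-substituted ring; a tertiary amine base is used so that no amine can displace the activated fluorine or condense with the aldehyde, and the linear alkyne keeps the hydroxyl away from C2.

**Step 4**
Reactants: 8 2-fluoro-3-(3-hydroxy-3-methylbut-1-yn-1-yl)-4-(methoxymethoxy)benzaldehyde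
Product: 9 2-fluoro-3-[(Z)-3-hydroxy-3-methylbut-1-enyl]-4-(methoxymethoxy)benzaldehyde
Conditions: H2 (1 atm), Pd/CaCO3 poisoned with Pb(OAc)2, quinoline, EtOAc, rt
Reagents that add atoms: none
Why: Lindlar semi-hydrogenation delivers both hydrogens to one face of the alkyne on the poisoned surface and should give the Z alkene; aryl aldehyde, aryl fluoride and MOM ether are not reduced under these conditions.

**Step 5**
Reactants: 9 2-fluoro-3-[(Z)-3-hydroxy-3-methylbut-1-enyl]-4-(methoxymethoxy)benzaldehyde
Product: 10 5-(methoxymethoxy)-2,2-dimethyl-2H-chromene-8-carbaldehyde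
Conditions: Cs2CO3, DMF, 80 °C
Reagents that add atoms: none
Why: The carbonate generates the tertiary alkoxide, which adds to the fluorine-bearing carbon C2 to give a Meisenheimer anion whose charge is carried by the ring and the ortho formyl oxygen; loss of fluoride restores the arene (addition–elimination). The closest known reaction type is the intramolecular etherification of ortho-fluorobenzaldehydes by tethered alkoxides. The pyran closes in a six-membered, 6-exo-trig mode with respect to the C2–C1 π bond that takes up the charge, helped by the gem-dimethyl group and by the Z alkene, which the two flanking substituents twist out of the ring plane so that the oxygen lies over the ring. No stereocentre is formed. The step needs selectivity between C2 and C4, because the formyl group activates its para carbon C4 as well and the twisted side chain can reach either neighbour. The substrate secures C2 because fluorine makes its ipso carbon much more electrophilic and is a far better leaving group than the MOM-oxy group on C4. The E isomer cannot reach the ring, so the geometry set in step 4 is a prerequisite. The aldehyde has no α-hydrogen and the tertiary alkoxide cannot transfer hydride, so aldol and hydride-transfer side reactions have no pathway.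

**Step 6**
Reactants: 11 diphenylphosphine oxide; 12 pyrrolidine
Product: 13 1-[(diphenylphosphoryl)methyl]pyrrolidine
Conditions: paraformaldehyde, toluene, 110 °C, Dean–Stark
Reagents that add atoms: formaldehyde (used as paraformaldehyde), C=O
Why: Kabachnik–Fields (phospha-Mannich) condensation: the iminium ion from pyrrolidine and formaldehyde is captured by the P–H compound, and removal of water drives the reaction.

**Step 7**
Reactants: 13 1-[(diphenylphosphoryl)methyl]pyrrolidine; 10 5-(methoxymethoxy)-2,2-dimethyl-2H-chromene-8-carbaldehyde
Product: 16 1-{(E)-2-[5-(methoxymethoxy)-2,2-dimethyl-2H-chromen-8-yl]ethenyl}pyrrolidine, via lithiated phosphine oxide 14 (not isolated), via lithium alkoxide adduct 15 (not isolated)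
Conditions: 13, n-BuLi, THF, −78 °C; add 10, −78 to 0 °C; KOt-Bu, 0 °C to rt; non-aqueous work-up
Reagents that add atoms: none
Why: Horner–Wittig olefination with an α-amino phosphine oxide: the carbanion adds to the non-enolisable aldehyde, and after exchange to potassium the alkoxide expels diphenylphosphinate by syn elimination to give the conjugated enamine directly, with no acid and no free arylacetaldehyde; the E isomer is expected to prevail and the geometry has no bearing on step 10.

**Step 8**
Reactants: 17 phloroglucinol (benzene-1,3,5-triol)
Product: 18 1,3,5-tris(methoxymethoxy)benzene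
Conditions: NaH, MOMCl, DMF, 0 °C to rt
Reagents that add atoms: chloromethyl methyl ether, COCCl
Why: Threefold O-alkylation of the phenoxide with a hard, oxocarbenium-like electrophile, which favours oxygen over ring carbon.

**Step 9**
Reactants: 18 1,3,5-tris(methoxymethoxy)benzene
Product: 21 2,4,6-tris(methoxymethoxy)benzoic acid, via aryllithium 19 (not isolated), via lithium carboxylate 20 (not isolated)
Conditions: n-BuLi, THF, 0 °C; CO2, −78 °C to rt; cold dilute HCl to pH 4
Reagents that add atoms: carbon dioxide, O=C=O
Why: Directed ortho-metalation at a position flanked by two MOM ethers (all three ring positions are equivalent) followed by carboxylation; a brief cold acidification to pH 4 should leave the aryl MOM ethers intact, and the acid is used promptly.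

**Step 10**
Reactants: 21 2,4,6-tris(methoxymethoxy)benzoic acid; 16 1-{(E)-2-[5-(methoxymethoxy)-2,2-dimethyl-2H-chromen-8-yl]ethenyl}pyrrolidine
Product: 23 2-[5-(methoxymethoxy)-2,2-dimethyl-2H-chromen-8-yl]-3-(pyrrolidin-1-yl)-1-[2,4,6-tris(methoxymethoxy)phenyl]prop-2-en-1-one, via acid chloride 22 (not isolated)
Conditions: 21, 1-chloro-N,N,2-trimethylprop-1-en-1-amine, CH2Cl2, 0 °C to rt; then 16, Et3N, CH2Cl2, 0 to 40 °C
Reagents that add atoms: none
Why: Stork-type C-acylation of an enamine: the α-chloroenamine forms the acid chloride without releasing HCl, so the MOM ethers are safe; the aryl-bearing enamine carbon attacks the acyl chloride and Et3N deprotonates the iminium ion to give the vinylogous amide, and the aroyl chloride cannot form a ketene.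

**Step 11**
Reactants: 23 2-[5-(methoxymethoxy)-2,2-dimethyl-2H-chromen-8-yl]-3-(pyrrolidin-1-yl)-1-[2,4,6-tris(methoxymethoxy)phenyl]prop-2-en-1-one
Product: 25 sophoraisoflavone A, 5,7-dihydroxy-3-(5-hydroxy-2,2-dimethyl-2H-chromen-8-yl)-4H-chromen-4-one, via tetrahydroxy enaminone 24 (not isolated)
Conditions: 3 M aq. HCl, MeOH/THF, 50 °C
Reagents that add atoms: none
Why: Acid-catalysed methanolysis removes the four MOM ethers, and an ortho hydroxyl of ring A adds to the protonated enaminone at C2 and expels pyrrolidine (the usual chromone closure of 2-hydroxyaryl enaminones); ring A is symmetric so either hydroxyl gives the same product, and aryl MOM removal under these conditions is established on 2,2-dimethylchromene-containing flavonoids.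

## Compound list

1 | 2-fluoro-4-hydroxybenzaldehyde | O=Cc1ccc(O)cc1F | starting material
2 | 2-fluoro-4-(methoxymethoxy)benzaldehyde | COCOc1ccc(C=O)c(F)c1 | intermediate
3 | lithium [2-fluoro-4-(methoxymethoxy)phenyl](4-methylpiperazin-1-yl)methanolate (racemic) | [Li]OC(N1CCN(C)CC1)c1ccc(OCOC)cc1F | intermediate
4 | lithium [2-fluoro-3-lithio-4-(methoxymethoxy)phenyl](4-methylpiperazin-1-yl)methanolate (racemic) | [Li]OC(N1CCN(C)CC1)c1ccc(OCOC)c([Li])c1F | intermediate
5 | lithium [2-fluoro-3-iodo-4-(methoxymethoxy)phenyl](4-methylpiperazin-1-yl)methanolate (racemic) | [Li]OC(N1CCN(C)CC1)c1ccc(OCOC)c(I)c1F | intermediate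
6 | 2-fluoro-3-iodo-4-(methoxymethoxy)benzaldehyde | COCOc1ccc(C=O)c(F)c1I | intermediate
7 | 2-methylbut-3-yn-2-ol | C#CC(C)(C)O | starting material
8 | 2-fluoro-3-(3-hydroxy-3-methylbut-1-yn-1-yl)-4-(methoxymethoxy)benzaldehyde | COCOc1ccc(C=O)c(F)c1C#CC(C)(C)O | intermediate
9 | 2-fluoro-3-[(Z)-3-hydroxy-3-methylbut-1-enyl]-4-(methoxymethoxy)benzaldehyde | COCOc1ccc(C=O)c(F)c1/C=C\C(C)(C)O | intermediate
10 | 5-(methoxymethoxy)-2,2-dimethyl-2H-chromene-8-carbaldehyde | COCOc1ccc(C=O)c2c1C=CC(C)(C)O2 | intermediate
11 | diphenylphosphine oxide | O=[PH](c1ccccc1)c1ccccc1 | starting material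
12 | pyrrolidine | C1CCNC1 | starting material
13 | 1-[(diphenylphosphoryl)methyl]pyrrolidine | O=P(CN1CCCC1)(c1ccccc1)c1ccccc1 | intermediate
14 | [(diphenylphosphoryl)(pyrrolidin-1-yl)methyl]lithium | [Li]C(N1CCCC1)P(=O)(c1ccccc1)c1ccccc1 | intermediate
15 | lithium 2-(diphenylphosphoryl)-1-[5-(methoxymethoxy)-2,2-dimethyl-2H-chromen-8-yl]-2-(pyrrolidin-1-yl)ethan-1-olate (mixture of diastereomers) | [Li]OC(c1ccc(OCOC)c2c1OC(C)(C)C=C2)C(N1CCCC1)P(=O)(c1ccccc1)c1ccccc1 | intermediate
16 | 1-{(E)-2-[5-(methoxymethoxy)-2,2-dimethyl-2H-chromen-8-yl]ethenyl}pyrrolidine | COCOc1ccc(/C=C/N2CCCC2)c2c1C=CC(C)(C)O2 | intermediate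
17 | phloroglucinol (benzene-1,3,5-triol) | Oc1cc(O)cc(O)c1 | starting material
18 | 1,3,5-tris(methoxymethoxy)benzene | COCOc1cc(OCOC)cc(OCOC)c1 | intermediate
19 | 2,4,6-tris(methoxymethoxy)phenyllithium | [Li]c1c(OCOC)cc(OCOC)cc1OCOC | intermediate
20 | lithium 2,4,6-tris(methoxymethoxy)benzoate | [Li]OC(=O)c1c(OCOC)cc(OCOC)cc1OCOC | intermediate
21 | 2,4,6-tris(methoxymethoxy)benzoic acid | OC(=O)c1c(OCOC)cc(OCOC)cc1OCOC | intermediate
22 | 2,4,6-tris(methoxymethoxy)benzoyl chloride | ClC(=O)c1c(OCOC)cc(OCOC)cc1OCOC | intermediate
23 | 2-[5-(methoxymethoxy)-2,2-dimethyl-2H-chromen-8-yl]-3-(pyrrolidin-1-yl)-1-[2,4,6-tris(methoxymethoxy)phenyl]prop-2-en-1-one | COCOc1cc(OCOC)c(C(=O)C(=CN2CCCC2)c2ccc(OCOC)c3c2OC(C)(C)C=C3)c(OCOC)c1 | intermediate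
24 | 2-(5-hydroxy-2,2-dimethyl-2H-chromen-8-yl)-3-(pyrrolidin-1-yl)-1-(2,4,6-trihydroxyphenyl)prop-2-en-1-one | Oc1cc(O)c(C(=O)C(=CN2CCCC2)c2ccc(O)c3c2OC(C)(C)C=C3)c(O)c1 | intermediate
25 | sophoraisoflavone A, 5,7-dihydroxy-3-(5-hydroxy-2,2-dimethyl-2H-chromen-8-yl)-4H-chromen-4-one | CC1(C)C=Cc2c(O)ccc(-c3coc4cc(O)cc(O)c4c3=O)c2O1 | target

## Step count and risk

Total step count: 11. Longest linear sequence: 8 steps (steps 1, 2, 3, 4, 5, 7, 10 and 11); steps 6, 8 and 9 are side branches.

**Step 5 (key step).** The most likely failure is slow addition of the hindered tertiary alkoxide, because the para MOM-oxy group feeds electron density into the formyl group and weakens its activation. Base-mediated degradation of the aldehyde, or attack at C4 with loss of the MOM-oxy group, could then compete. The fallback sets out from 2 and 7 and forms the pyran by a pericyclic sequence. The sodium alkoxide of 7 (NaH, DMF) displaces the unhindered fluorine of 2 intermolecularly to give 4-(methoxymethoxy)-2-[(2-methylbut-3-yn-2-yl)oxy]benzaldehyde F1. Heating F1 in N,N-diethylaniline at about 160 °C brings about a propargyl Claisen rearrangement to C3, the only free ortho position, followed by enolisation, 1,5-hydrogen shift and oxa-six-electron closure. The route is rejoined at 10.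

**Step 10.** C-acylation of the moderately nucleophilic styryl enamine by a 2,6-disubstituted, electron-rich aroyl chloride may be slow. Hydrolysis of the enamine or acid chloride by adventitious water, or MOM loss through traces of HCl, would then take over. The fallback sets out from 16 and builds the C3–C4 bond through a deoxybenzoin.
- 16 is hydrolysed on buffered wet silica to 2-[5-(methoxymethoxy)-2,2-dimethyl-2H-chromen-8-yl]acetaldehyde F2.
- Aryllithium 19 (from 18 as in step 9), transmetalated with CeCl3 to suppress enolisation, adds to F2 to give racemic 2-[5-(methoxymethoxy)-2,2-dimethyl-2H-chromen-8-yl]-1-[2,4,6-tris(methoxymethoxy)phenyl]ethan-1-ol F3.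
- Dess–Martin oxidation gives 2-[5-(methoxymethoxy)-2,2-dimethyl-2H-chromen-8-yl]-1-[2,4,6-tris(methoxymethoxy)phenyl]ethan-1-one F4.
- Condensation with N,N-dimethylformamide dimethyl acetal gives 3-(dimethylamino)-2-[5-(methoxymethoxy)-2,2-dimethyl-2H-chromen-8-yl]-1-[2,4,6-tris(methoxymethoxy)phenyl]prop-2-en-1-one F5.
- F5 is treated under the conditions of step 11 and the route is rejoined at 25.

**Step 11.** Protic acid may add methanol or chloride across the electron-rich chromene double bond, or oligomerise it, before all four MOM groups are gone. Acid-promoted loss of the C2 carbon from the hydrolysed enaminone (retro-Claisen) is a second risk. The fallback sets out from 23 and separates deprotection from ring closure without free Brønsted acid. TMSOTf with 2,2'-bipyridyl in CH2Cl2 at 0 °C converts the aryl MOM ethers into silyl ethers, giving 2-[2,2-dimethyl-5-(trimethylsilyloxy)-2H-chromen-8-yl]-3-(pyrrolidin-1-yl)-1-[2,4,6-tris(trimethylsilyloxy)phenyl]prop-2-en-1-one F6. Mild hydrolysis releases 24, which is closed by warming in ethanol containing acetic acid. The route is rejoined at 25.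

**Step 2.** Incomplete masking of the aldehyde, metalation at a position other than C3, or loss of LiF from the aryllithium on warming would erode this one-pot step. The fallback sets out from 2 and protects the aldehyde in a separate operation. Trimethyl orthoformate with catalytic pyridinium p-toluenesulfonate in methanol gives 1-(dimethoxymethyl)-2-fluoro-4-(methoxymethoxy)benzene F7. Lithiation with n-BuLi at −78 °C and iodination give 1-(dimethoxymethyl)-2-fluoro-3-iodo-4-(methoxymethoxy)benzene F8. Brief hydrolysis with pyridinium p-toluenesulfonate in wet acetone rejoins the route at 6.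

## Further compounds

F1 | step 5 | 4-(methoxymethoxy)-2-[(2-methylbut-3-yn-2-yl)oxy]benzaldehyde | COCOc1ccc(C=O)c(OC(C)(C)C#C)c1
F2 | step 10 | 2-[5-(methoxymethoxy)-2,2-dimethyl-2H-chromen-8-yl]acetaldehyde | COCOc1ccc(CC=O)c2c1C=CC(C)(C)O2
F3 | step 10 | 2-[5-(methoxymethoxy)-2,2-dimethyl-2H-chromen-8-yl]-1-[2,4,6-tris(methoxymethoxy)phenyl]ethan-1-ol (racemic) | COCOc1cc(OCOC)c(C(O)Cc2ccc(OCOC)c3c2OC(C)(C)C=C3)c(OCOC)c1
F4 | step 10 | 2-[5-(methoxymethoxy)-2,2-dimethyl-2H-chromen-8-yl]-1-[2,4,6-tris(methoxymethoxy)phenyl]ethan-1-one | COCOc1cc(OCOC)c(C(=O)Cc2ccc(OCOC)c3c2OC(C)(C)C=C3)c(OCOC)c1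
F5 | step 10 | 3-(dimethylamino)-2-[5-(methoxymethoxy)-2,2-dimethyl-2H-chromen-8-yl]-1-[2,4,6-tris(methoxymethoxy)phenyl]prop-2-en-1-one | COCOc1cc(OCOC)c(C(=O)C(=CN(C)C)c2ccc(OCOC)c3c2OC(C)(C)C=C3)c(OCOC)c1
F6 | step 11 | 2-[2,2-dimethyl-5-(trimethylsilyloxy)-2H-chromen-8-yl]-3-(pyrrolidin-1-yl)-1-[2,4,6-tris(trimethylsilyloxy)phenyl]prop-2-en-1-one | C[Si](C)(C)Oc1cc(O[Si](C)(C)C)c(C(=O)C(=CN2CCCC2)c2ccc(O[Si](C)(C)C)c3c2OC(C)(C)C=C3)c(O[Si](C)(C)C)c1
F7 | step 2 | 1-(dimethoxymethyl)-2-fluoro-4-(methoxymethoxy)benzene | COCOc1ccc(C(OC)OC)c(F)c1
F8 | step 2 | 1-(dimethoxymethyl)-2-fluoro-3-iodo-4-(methoxymethoxy)benzene | COCOc1ccc(C(OC)OC)c(F)c1I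
A1 | alternative 1 | 3-[2-hydroxy-3-(3-methylbut-2-enyl)-4-(triisopropylsilyloxy)phenyl]-5,7-bis(methoxymethoxy)chromen-4-one | COCOc1cc(OCOC)c2c(c1)occ(-c1ccc(O[Si](C(C)C)(C(C)C)C(C)C)c(CC=C(C)C)c1O)c2=O
A2 | alternative 1 | (E)-4-[5,7-bis(methoxymethoxy)-4-oxo-4H-chromen-3-yl]-1-diazobut-3-en-2-one | COCOc1cc(OCOC)c2c(c1)occ(/C=C/C(=O)C=[N+]=[N-])c2=O
A3 | alternative 1 | triisopropyl[(5-methylhex-4-en-1-yn-1-yl)oxy]silane | CC(C)=CCC#CO[Si](C(C)C)(C(C)C)C(C)C
A4 | alternative 2 | 3-[2,2-dimethyl-5-(triisopropylsilyloxy)-2H-chromen-8-yl]-5,7-bis(triisopropylsilyloxy)chromen-4-one | O=c1c(-c2ccc(O[Si](C(C)C)(C(C)C)C(C)C)c3c2OC(C)(C)C=C3)coc2cc(O[Si](C(C)C)(C(C)C)C(C)C)cc(O[Si](C(C)C)(C(C)C)C(C)C)c12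
A5 | alternative 2 | (Z)-3-[3,5-bis(triisopropylsilyloxy)phenoxy]-2-[2,2-dimethyl-5-(triisopropylsilyloxy)-2H-chromen-8-yl]prop-2-enoic acid | OC(=O)/C(=C\Oc1cc(O[Si](C(C)C)(C(C)C)C(C)C)cc(O[Si](C(C)C)(C(C)C)C(C)C)c1)c1ccc(O[Si](C(C)C)(C(C)C)C(C)C)c2c1OC(C)(C)C=C2
A6 | alternative 3 | 5,7-bis(methoxymethoxy)-3-[5-(methoxymethoxy)-2,2-dimethyl-2H-chromen-8-yl]-2-(trimethylsilyl)chromen-4-one | COCOc1cc(OCOC)c2c(c1)oc([Si](C)(C)C)c(-c1ccc(OCOC)c3c1OC(C)(C)C=C3)c2=O
A7 | alternative 3 | 2-hydroxy-4,6-bis(methoxymethoxy)benzaldehyde | COCOc1cc(O)c(C=O)c(OCOC)c1
A8 | alternative 3 | {[5-(methoxymethoxy)-2,2-dimethyl-2H-chromen-8-yl]ethynyl}trimethylsilane | COCOc1ccc(C#C[Si](C)(C)C)c2c1C=CC(C)(C)O2
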